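**Plan**

- Cuts (germacrane numbering): C11=C13 (carried as CH2NMe2), the C8 ester C–O, the furanone O–C3 bond (back to a 10-hydroxy-1,3-diketone), then C8–C9 together with O–C10 (isoxazoline → nitrile oxide + isopropenyl group), C1–C2 (aldol), C3–C4 (Stille), C4=C5 (Wittig), C11–C13 (Mannich), C7–C8 (radical addition to a butenolide).
- Enabling feature: in the 10-membered carbocycle C1–C10, the carbinol C8 and the fully substituted ether carbon C10 (CH3, O, next to the C1 carbonyl) are 1,3-related across the C9 methylene. This aldol-type unit is a latent 5,5-disubstituted isoxazoline, i.e. a nitrile oxide at C8 and a 1,1-disubstituted alkene C9=C10.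
- Forward order: the γ-lactone comes from the chiral pool; the chain C5–C1/C10 is built on it; the 10-membered carbocycle and a temporary isoxazoline ring close in one cycloaddition; N–O cleavage and reduction give the 8,10-diol; the furanone ring closes last by cyclodehydration; the methylene is unmasked.
- Stereochemistry: C6 from (S)-5-(hydroxymethyl)furan-2(5H)-one; C7 by anti radical addition; Z-C4=C5 from the iodo-Wittig step; a temporary C1 carbinol by reagent-controlled aldol; C10 relayed from C1 in the cycloaddition; C8 by hydroxyl-directed anti reduction from C10; the ester centre from (S)-2-methylbutanoic acid.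

Key step: step 10

Remark: germacrane numbering is used for all intermediates (lactone O–C6, C7, C11, C12; C13 exocyclic; C14 on C10; C15 on C4); compounds 1, 10 and 21 are taken as commercial.

**Route**

Step 1
Reactants: 1 (S)-5-(hydroxymethyl)furan-2(5H)-one
Product: 2 (S)-5-[(triethylsilyloxy)methyl]furan-2(5H)-one
Conditions: Et3SiCl, imidazole, CH2Cl2, 0 °C
Reagents that add atoms: chlorotriethylsilane, CC[Si](Cl)(CC)CC
Why: Silyl ether formation on a primary alcohol is routine, and the triethylsilyl group is chosen because it survives steps 2 and 3 but can be oxidised off directly in step 4.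

Step 2
Reactants: 2 (S)-5-[(triethylsilyloxy)methyl]furan-2(5H)-one
Product: 3 (4S,5S)-4-(1,3-dioxolan-2-yl)-5-[(triethylsilyloxy)methyl]dihydrofuran-2(3H)-one
Conditions: 1,3-dioxolane (solvent), Ph2CO (10 mol %), hν (350 nm), 20 °C
Reagents that add atoms: 1,3-dioxolane, C1COCO1
Why: Benzophenone-sensitised photochemical radical conjugate addition (Giese type) of the 1,3-dioxolan-2-yl radical is well precedented for 5-substituted 2(5H)-furanones; the radical attacks C7 anti to the C6 side chain, which sets C7 trans to C6 and brings in C8 at the aldehyde oxidation level.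

Step 3
Reactants: 3 (4S,5S)-4-(1,3-dioxolan-2-yl)-5-[(triethylsilyloxy)methyl]dihydrofuran-2(3H)-one
Product: 5 (3R,4S,5S)-3-[(dimethylamino)methyl]-4-(1,3-dioxolan-2-yl)-5-[(triethylsilyloxy)methyl]dihydrofuran-2(3H)-one, via lithium enolate 4 (not isolated)
Conditions: LiN(iPr)2, THF, −78 °C; [Me2N=CH2]I, −78 to 0 °C
Reagents that add atoms: N,N-dimethylmethyleneiminium iodide (Eschenmoser's salt), C[N+](C)=C.[I-]
Why: Mannich reaction of the lactone enolate, in which the iminium ion enters trans to the C7 substituent (C11 is a temporary centre); the β-amino lactone is the standard masked form of the α-methylene lactone and is inert as a dipolarophile and Michael acceptor until step 16.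

Step 4
Reactants: 5 (3R,4S,5S)-3-[(dimethylamino)methyl]-4-(1,3-dioxolan-2-yl)-5-[(triethylsilyloxy)methyl]dihydrofuran-2(3H)-one
Product: 6 (2S,3S,4R)-4-[(dimethylamino)methyl]-3-(1,3-dioxolan-2-yl)-5-oxotetrahydrofuran-2-carbaldehyde
Conditions: (COCl)2, DMSO, CH2Cl2, −78 to −30 °C; Et3N, −78 to 0 °C
Reagents that add atoms: none
Why: Swern oxidation, under which a primary triethylsilyl ether is cleaved and oxidised to the aldehyde in one operation (a known variant) while the acetal and the tertiary amine are untouched; the α-acyloxy aldehyde is used at once to avoid epimerisation at C6.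

Step 5
Reactants: 6 (2S,3S,4R)-4-[(dimethylamino)methyl]-3-(1,3-dioxolan-2-yl)-5-oxotetrahydrofuran-2-carbaldehyde
Product: 7 (3R,4S,5S)-3-[(dimethylamino)methyl]-4-(1,3-dioxolan-2-yl)-5-[(Z)-2-iodoprop-1-en-1-yl]dihydrofuran-2(3H)-one
Conditions: [Ph3PCH(I)CH3]I, NaN(SiMe3)2, THF, −78 °C; 6, −78 to −20 °C
Reagents that add atoms: (1-iodoethylidene)triphenylphosphorane (from the phosphonium iodide), CC(I)=P(c1ccccc1)(c1ccccc1)c1ccccc1
Why: Wittig olefination with the α-iodo ylide (Stork–Zhao type) is known to give (Z)-2-iodoalk-2-enes, so iodine, the later point of attachment of C3, lies cis to C6 as the Z-C4=C5 bond of the target requires.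

Step 6
Reactants: 7 (3R,4S,5S)-3-[(dimethylamino)methyl]-4-(1,3-dioxolan-2-yl)-5-[(Z)-2-iodoprop-1-en-1-yl]dihydrofuran-2(3H)-one
Product: 9 (3R,4S,5R)-3-[(dimethylamino)methyl]-4-(1,3-dioxolan-2-yl)-5-[(Z)-2-methyl-3-oxobut-1-en-1-yl]dihydrofuran-2(3H)-one, via dienyl ethyl ether 8 (not isolated)
Conditions: Bu3SnC(OEt)=CH2, Pd(PPh3)4 (5 mol %), CuI, CsF, DMF, 45 °C; 1 M HCl, THF, 0 °C
Reagents that add atoms: tributyl(1-ethoxyvinyl)stannane, CCCC[Sn](CCCC)(CCCC)C(=C)OCC; water, O
Why: Stille coupling of a vinyl iodide with an α-alkoxyvinylstannane proceeds with retention of alkene geometry, and mild acid hydrolysis of the enol ether (an acetyl anion equivalent) unveils the methyl ketone without opening the dioxolane.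

Step 7
Reactants: 9 (3R,4S,5R)-3-[(dimethylamino)methyl]-4-(1,3-dioxolan-2-yl)-5-[(Z)-2-methyl-3-oxobut-1-en-1-yl]dihydrofuran-2(3H)-one; 10 methacrolein
Product: 12 (3R,4S,5R)-3-[(dimethylamino)methyl]-4-(1,3-dioxolan-2-yl)-5-[(1Z,5S)-5-hydroxy-2,6-dimethyl-3-oxohepta-1,6-dien-1-yl]dihydrofuran-2(3H)-one, via boron enolate 11 (not isolated)
Conditions: (+)-Ipc2BCl, Et3N, Et2O, −78 to 0 °C; 10, −78 to −20 °C; MeOH, pH 7 buffer, 0 °C
Reagents that add atoms: none
Why: Paterson aldol reaction, in which the enol diisopinocampheylborinate of the methyl ketone adds to the aldehyde through a cyclic boron transition state under reagent control; this is expected to set the temporary C1 carbinol as S (the antipodal borane would give the epimer), and the lactone is not enolised under these soft conditions.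

Step 8
Reactants: 12 (3R,4S,5R)-3-[(dimethylamino)methyl]-4-(1,3-dioxolan-2-yl)-5-[(1Z,5S)-5-hydroxy-2,6-dimethyl-3-oxohepta-1,6-dien-1-yl]dihydrofuran-2(3H)-one
Product: 13 tert-butyldimethylsilyl ether of 12 at the (5S)-hydroxyl (C1–OTBS)
Conditions: tBuMe2SiOTf, 2,6-lutidine, CH2Cl2, −78 °C
Reagents that add atoms: tert-butyldimethylsilyl triflate, CC(C)(C)[Si](C)(C)OS(=O)(=O)C(F)(F)F
Why: Silyl ether formation protects the C1 alcohol through steps 9 to 13 and supplies the allylic silyloxy group that is to steer the cycloaddition.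

Step 9
Reactants: 13 tert-butyldimethylsilyl ether of 12
Product: 15 (E)-aldoxime at C8 (13 with the dioxolane replaced by CH=NOH), via aldehyde 14 (not isolated)
Conditions: PPTS, acetone/H2O, 50 °C; NH2OH·HCl, NaOAc, EtOH, 0 °C
Reagents that add atoms: hydroxylamine hydrochloride, Cl.NO
Why: Acid-catalysed acetal hydrolysis followed by oxime condensation, in which the aldehyde reacts far faster than the hindered conjugated C3 ketone; β-elimination of the lactone oxygen from 14 is disfavoured because the C6–O bond lies close to the nodal plane of the C7 enol.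

Step 10
Reactants: 15 (E)-aldoxime at C8
Product: 18 bridged isoxazoline (10-membered carbocycle C1–C10 with the C8=N–O–C10 bridge; 1S-OTBS, 3-oxo, 4Z, 10-methyl, 6,12-lactone, 11-CH2NMe2; C6, C7 and C10 configured as in 27), via hydroximoyl chloride 16 (not isolated), via nitrile oxide 17 (not isolated)
Conditions: NCS, HCl (1 equiv), DMF, 0 °C; syringe-pump addition to Et3N, CH2Cl2 (final 1 mM), 25 °C
Reagents that add atoms: none
Why: NCS chlorinates the aldoxime while the amine is protonated, and Et3N then releases nitrile oxide 17 slowly at high dilution; it adds across C9=C10 in a concerted, asynchronous (3+2) cycloaddition that forms C8–C9 and O–C10 in one event, the closest known reaction type being the intramolecular nitrile oxide–alkene cycloaddition used for medium and large carbocycles. The 10-membered carbocycle C1–C10 is closed in the bridged (10-endo) mode, with C8 bonding to the distal CH2 terminus C9, and the same event closes the temporary 5-membered isoxazoline ring C8=N–O–C10–C9; the fused mode would need a C8–C10 bond, a 9-membered ring and the contra-electronic orientation on a 1,1-disubstituted alkene. The new quaternary centre C10 is controlled by the adjacent (1S)-silyloxy centre through the inside-alkoxy arrangement (OSi inside, the C2 chain anti to the incoming oxygen), which exposes the Re face of C10 (C1 > C9 > C14) and leads to 10R; the tether, stiffened by the trans-fused lactone and the Z-C4=C5 bond, has to agree with this preference. Chemoselectivity is secured because C9=C10 is the only alkene the dipole can reach (C4=C5 is trisubstituted, conjugated and geometrically out of range) and because the α-methylene lactone, the best dipolarophile of the target, is still masked as the amine. The isoxazoline holds the C8 oxygenation level, the later furanone oxygen on C10 and the methyl-bearing quaternary centre in latent form.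

Step 11
Reactants: 18 bridged isoxazoline
Product: 19 10-hydroxy-3,8-dioxo macrocycle (β-hydroxy ketone; 1S-OTBS, 4Z, 6,12-lactone, 11-CH2NMe2)
Conditions: Mo(CO)6, MeCN/H2O, 80 °C
Reagents that add atoms: water, O
Why: Reductive N–O cleavage of an isoxazoline with Mo(CO)6 in wet acetonitrile, followed by hydrolysis of the β-hydroxy imine (the isoxazoline route to aldols), should give the β-hydroxy ketone with the tertiary C10 carbinol intact and no stereocentre touched.

Step 12
Reactants: 19 10-hydroxy-3,8-dioxo macrocycle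
Product: 20 8,10-dihydroxy-3-oxo macrocycle (8R, 1,3-anti diol)
Conditions: Me4NBH(OAc)3, MeCN/AcOH (1:1), −30 °C
Reagents that add atoms: none
Why: Evans–Saksena reduction, in which the C10 hydroxyl exchanges onto boron and delivers hydride internally through a chair transition state to the C8 ketone; this gives the 1,3-anti diol (8R) required by the target, while the C3 enone, which has no free β-hydroxyl, and the lactone are not reduced.

Step 13
Reactants: 20 8,10-dihydroxy-3-oxo macrocycle; 21 (S)-2-methylbutanoic acid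
Product: 22 8-O-[(S)-2-methylbutanoyl] ester of 20
Conditions: DCC, DMAP (cat.), CH2Cl2, 0 °C to rt
Reagents that add atoms: none
Why: Steglich esterification acylates the secondary C8 hydroxyl in preference to the tertiary C10 hydroxyl, and the carbodiimide conditions avoid ketene formation so that the α-centre of the acid is retained.

Step 14
Reactants: 22 8-O-[(S)-2-methylbutanoyl] ester
Product: 23 1,10-dihydroxy-3-oxo 8-ester (desilylated 22)
Conditions: HF·pyridine, THF/pyridine, 0 °C to rt
Reagents that add atoms: none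
Why: Fluoride-mediated desilylation frees the C1 hydroxyl without touching the ester, the lactone or the tertiary alcohol.

Step 15
Reactants: 23 1,10-dihydroxy-3-oxo 8-ester
Product: 25 13-(dimethylamino)-11,13-dihydro derivative of the target (furanone closed), via hydroxy diketone 24 (not isolated)
Conditions: SO3·pyridine, DMSO, iPr2NEt, CH2Cl2, 0 °C; TsOH·H2O (cat.), CH2Cl2, rt
Reagents that add atoms: none
Why: Parikh–Doering oxidation of the secondary C1 alcohol of the 1,2-diol gives the 10-hydroxy-1,3-diketone without glycol cleavage, and acid-catalysed cyclodehydration (attack of the C10 hydroxyl on C3, loss of water), the classical 3(2H)-furanone synthesis, closes the oxygen bridge without affecting C10.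

Step 16
Reactants: 25 13-(dimethylamino)-11,13-dihydro derivative of the target
Product: 27 target, (6R,7R,8R,10R)-8-[(S)-2-methylbutanoyloxy]-1-oxo-3,10-epoxygermacra-2,4Z,11(13)-trien-12,6-olide, via ammonium iodide 26 (not isolated)
Conditions: MeI, MeOH, rt; NaHCO3, H2O/CH2Cl2, rt
Reagents that add atoms: none
Why: Exhaustive N-methylation and E1cB (Hofmann-type) elimination of trimethylamine under bicarbonate regenerates the α-methylene lactone under conditions mild enough for the furanone, the ester and the C6 centre.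

**Compound list**

1 | (S)-5-(hydroxymethyl)furan-2(5H)-one | O=C1O[C@H](CO)C=C1 | starting material
2 | (S)-5-[(triethylsilyloxy)methyl]furan-2(5H)-one | O=C1O[C@H](CO[Si](CC)(CC)CC)C=C1 | intermediate
3 | (4S,5S)-4-(1,3-dioxolan-2-yl)-5-[(triethylsilyloxy)methyl]dihydrofuran-2(3H)-one | O=C1O[C@H](CO[Si](CC)(CC)CC)[C@@H](C2OCCO2)C1 | intermediate
4 | lithium enolate of 3 | [Li]OC1=C[C@H](C2OCCO2)[C@@H](CO[Si](CC)(CC)CC)O1 | intermediate
5 | (3R,4S,5S)-3-[(dimethylamino)methyl]-4-(1,3-dioxolan-2-yl)-5-[(triethylsilyloxy)methyl]dihydrofuran-2(3H)-one | O=C1O[C@H](CO[Si](CC)(CC)CC)[C@@H](C2OCCO2)[C@@H]1CN(C)C | intermediate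
6 | (2S,3S,4R)-4-[(dimethylamino)methyl]-3-(1,3-dioxolan-2-yl)-5-oxotetrahydrofuran-2-carbaldehyde | O=C1O[C@H](C=O)[C@@H](C2OCCO2)[C@@H]1CN(C)C | intermediate
7 | (3R,4S,5S)-3-[(dimethylamino)methyl]-4-(1,3-dioxolan-2-yl)-5-[(Z)-2-iodoprop-1-en-1-yl]dihydrofuran-2(3H)-one | O=C1O[C@H](/C=C(/C)I)[C@@H](C2OCCO2)[C@@H]1CN(C)C | intermediate
8 | (3R,4S,5R)-3-[(dimethylamino)methyl]-4-(1,3-dioxolan-2-yl)-5-[(Z)-3-ethoxy-2-methylbuta-1,3-dien-1-yl]dihydrofuran-2(3H)-one | O=C1O[C@H](/C=C(/C)C(=C)OCC)[C@@H](C2OCCO2)[C@@H]1CN(C)C | intermediate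
9 | (3R,4S,5R)-3-[(dimethylamino)methyl]-4-(1,3-dioxolan-2-yl)-5-[(Z)-2-methyl-3-oxobut-1-en-1-yl]dihydrofuran-2(3H)-one | O=C1O[C@H](/C=C(/C)C(C)=O)[C@@H](C2OCCO2)[C@@H]1CN(C)C | intermediate
10 | methacrolein (2-methylprop-2-enal) | C=C(C)C=O | starting material
11 | enol diisopinocampheylborinate of 9 | O=C1O[C@H](/C=C(/C)C(=C)OB(C2CC3CC(C2C)C3(C)C)C2CC3CC(C2C)C3(C)C)[C@@H](C2OCCO2)[C@@H]1CN(C)C | intermediate
12 | (3R,4S,5R)-3-[(dimethylamino)methyl]-4-(1,3-dioxolan-2-yl)-5-[(1Z,5S)-5-hydroxy-2,6-dimethyl-3-oxohepta-1,6-dien-1-yl]dihydrofuran-2(3H)-one | O=C1O[C@H](/C=C(/C)C(=O)C[C@H](O)C(C)=C)[C@@H](C2OCCO2)[C@@H]1CN(C)C | intermediate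
13 | tert-butyldimethylsilyl ether of 12 (C1–OTBS, 1S) | O=C1O[C@H](/C=C(/C)C(=O)C[C@H](O[Si](C)(C)C(C)(C)C)C(C)=C)[C@@H](C2OCCO2)[C@@H]1CN(C)C | intermediate
14 | C8 aldehyde (13 with the dioxolane replaced by formyl) | O=C1O[C@H](/C=C(/C)C(=O)C[C@H](O[Si](C)(C)C(C)(C)C)C(C)=C)[C@@H](C=O)[C@@H]1CN(C)C | intermediate
15 | (E)-aldoxime of 14 | O=C1O[C@H](/C=C(/C)C(=O)C[C@H](O[Si](C)(C)C(C)(C)C)C(C)=C)[C@@H](/C=N/O)[C@@H]1CN(C)C | intermediate
16 | hydroximoyl chloride of 15 | O=C1O[C@H](/C=C(/C)C(=O)C[C@H](O[Si](C)(C)C(C)(C)C)C(C)=C)[C@@H](C(Cl)=NO)[C@@H]1CN(C)C | intermediate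
17 | nitrile oxide at C8 | O=C1O[C@H](/C=C(/C)C(=O)C[C@H](O[Si](C)(C)C(C)(C)C)C(C)=C)[C@@H](C#[N+][O-])[C@@H]1CN(C)C | intermediate
18 | bridged isoxazoline: carbocycle C1–C10 with C8=N–O–C10 bridge, 1S-OTBS, 3-oxo, 4Z, 10-methyl, trans-6,12-lactone, 11-CH2NMe2 (C6, C7, C10 as in 27) | CN(C)C[C@@H]1C(=O)O[C@@H]2/C=C(/C)C(=O)C[C@H](O[Si](C)(C)C(C)(C)C)[C@@]3(C)CC(=NO3)[C@@H]12 | intermediate
19 | 10-hydroxy-3,8-dioxo macrocycle (1S-OTBS, 4Z, lactone, 11-CH2NMe2) | CN(C)C[C@@H]1C(=O)O[C@@H]2/C=C(/C)C(=O)C[C@H](O[Si](C)(C)C(C)(C)C)[C@](C)(O)CC(=O)[C@@H]12 | intermediate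
20 | 8,10-dihydroxy-3-oxo macrocycle (8R, anti to the C10 hydroxyl) | CN(C)C[C@@H]1C(=O)O[C@@H]2/C=C(/C)C(=O)C[C@H](O[Si](C)(C)C(C)(C)C)[C@](C)(O)C[C@@H](O)[C@@H]12 | intermediate
21 | (S)-2-methylbutanoic acid | CC[C@H](C)C(=O)O | starting material
22 | 8-O-[(S)-2-methylbutanoyl] ester of 20 | CN(C)C[C@@H]1C(=O)O[C@@H]2/C=C(/C)C(=O)C[C@H](O[Si](C)(C)C(C)(C)C)[C@](C)(O)C[C@@H](OC(=O)[C@@H](C)CC)[C@@H]12 | intermediate
23 | 1,10-dihydroxy-3-oxo 8-ester (desilylated 22) | CN(C)C[C@@H]1C(=O)O[C@@H]2/C=C(/C)C(=O)C[C@H](O)[C@](C)(O)C[C@@H](OC(=O)[C@@H](C)CC)[C@@H]12 | intermediate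
24 | 10-hydroxy-1,3-dioxo 8-ester | CN(C)C[C@@H]1C(=O)O[C@@H]2/C=C(/C)C(=O)CC(=O)[C@](C)(O)C[C@@H](OC(=O)[C@@H](C)CC)[C@@H]12 | intermediate
25 | 13-(dimethylamino)-11,13-dihydro derivative of the target | CN(C)C[C@@H]1C(=O)O[C@@H]2/C=C(/C)C3=CC(=O)[C@@](C)(C[C@@H](OC(=O)[C@@H](C)CC)[C@@H]12)O3 | intermediate
26 | trimethylammonium iodide of 25 | C[N+](C)(C)C[C@@H]1C(=O)O[C@@H]2/C=C(/C)C3=CC(=O)[C@@](C)(C[C@@H](OC(=O)[C@@H](C)CC)[C@@H]12)O3.[I-] | intermediate
27 | (6R,7R,8R,10R)-8-[(S)-2-methylbutanoyloxy]-1-oxo-3,10-epoxygermacra-2,4Z,11(13)-trien-12,6-olide (CNP0174601.1) | C=C1C(=O)O[C@@H]2/C=C(/C)C3=CC(=O)[C@@](C)(C[C@@H](OC(=O)[C@@H](C)CC)[C@@H]12)O3 | target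

**Step count and risks**

Total step count: 16. Longest linear sequence: 16 steps (1 → 27); 10 and 21 enter as single commercial compounds.

The three steps most likely to fail:

Step 10. The nitrile oxide may dimerise or oligomerise faster than the 10-membered ring closes, or the tether may override the allylic control so that the wrong face of C9=C10 is attacked. The fallback makes the C8–C9 bond between two molecules and closes the ring at C3–C4 instead. It sets out from 7 and comes back at 18. Methacrolein 10 is converted by a catalytic asymmetric Mukaiyama acetate aldol reaction (silyl ketene acetal of ethyl acetate, Ti(OiPr)4/BINOL, the ligand enantiomer that gives the S carbinol) into ethyl (S)-3-hydroxy-4-methylpent-4-enoate F1. This is silylated (tBuMe2SiOTf, 2,6-lutidine) to ethyl (S)-3-[(tert-butyldimethylsilyl)oxy]-4-methylpent-4-enoate F2 and reduced with iBu2AlH at −78 °C to (S)-3-[(tert-butyldimethylsilyl)oxy]-4-methylpent-4-enal F3. Vinyl iodide 7 is taken through the conditions of step 9 to the iodo-alkenyl aldoxime F4, chlorinated with NCS to the hydroximoyl chloride F5 and dehydrochlorinated with Et3N to the nitrile oxide F6 in the presence of F3. This should give the intermolecular isoxazoline cycloadduct F7, with C10 set by the same inside-alkoxy preference, now free of any ring constraint. An intramolecular Nozaki–Hiyama–Kishi reaction (CrCl2, NiCl2 cat., DMSO/THF, high dilution) between the vinyl iodide carbon C4 and the aldehyde carbon C3 closes the 10-membered ring to the macrocyclic C3 allylic alcohol F8 (C3 epimers). Dess–Martin oxidation of F8 gives 18.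

Step 12. Exchange of the hindered tertiary C10 hydroxyl onto boron may be slow, so that intramolecular delivery is lost and facial selectivity at C8 is poor. The fallback gives up the directed reduction and corrects C8 by inversion. It sets out from 19 and comes back at 22. Compound 19 is reduced by external hydride (NaBH4, CeCl3, MeOH, −78 °C); if this gives mainly the 8-epimeric 8,10-diol F9, a Mitsunobu esterification with acid 21 (PPh3, diisopropyl azodicarboxylate, toluene) installs the ester with inversion at C8 and gives 22. If it gives 20, the route continues unchanged.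

Step 5. The basic, unstabilised ylide may epimerise the α-acyloxy aldehyde at C6 or give poor Z/E control. The fallback replaces the Wittig/Stille pair by one stabilised olefination. It sets out from 6 and comes back at 9, bypassing 7 and 8. A Still–Gennari-type Horner–Wadsworth–Emmons reaction of 6 with bis(2,2,2-trifluoroethyl) (3-oxobutan-2-yl)phosphonate (KN(SiMe3)2, 18-crown-6, THF, −78 °C) should form the Z-enone 9 directly.

**Further compounds**

F1 | step 10 | ethyl (S)-3-hydroxy-4-methylpent-4-enoate | CCOC(=O)C[C@H](O)C(C)=C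
F2 | step 10 | ethyl (S)-3-[(tert-butyldimethylsilyl)oxy]-4-methylpent-4-enoate | CCOC(=O)C[C@H](O[Si](C)(C)C(C)(C)C)C(C)=C
F3 | step 10 | (S)-3-[(tert-butyldimethylsilyl)oxy]-4-methylpent-4-enal | O=CC[C@H](O[Si](C)(C)C(C)(C)C)C(C)=C
F4 | step 10 | iodo-alkenyl aldoxime (7 with the dioxolane replaced by CH=NOH) | O=C1O[C@H](/C=C(/C)I)[C@@H](/C=N/O)[C@@H]1CN(C)C
F5 | step 10 | hydroximoyl chloride of F4 | O=C1O[C@H](/C=C(/C)I)[C@@H](C(Cl)=NO)[C@@H]1CN(C)C
F6 | step 10 | nitrile oxide from F5 | O=C1O[C@H](/C=C(/C)I)[C@@H](C#[N+][O-])[C@@H]1CN(C)C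
F7 | step 10 | intermolecular isoxazoline cycloadduct (vinyl iodide and C3 aldehyde) | O=CC[C@H](O[Si](C)(C)C(C)(C)C)[C@@]1(C)CC(=NO1)[C@H]1[C@H](CN(C)C)C(=O)O[C@@H]1/C=C(/C)I
F8 | step 10 | macrocyclic C3 allylic alcohol (3-hydroxy analogue of 18, C3 epimers) | CN(C)C[C@@H]1C(=O)O[C@@H]2/C=C(/C)C(O)C[C@H](O[Si](C)(C)C(C)(C)C)[C@@]3(C)CC(=NO3)[C@@H]12
F9 | step 12 | 8-epimeric 8,10-diol (8-epi-20) | CN(C)C[C@@H]1C(=O)O[C@@H]2/C=C(/C)C(=O)C[C@H](O[Si](C)(C)C(C)(C)C)[C@](C)(O)C[C@H](O)[C@@H]12
F0 | step 5 | none | none
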